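Two mirror-image substrates compete for one single-handed catalyst. The easy first step is to write what remains of each as a fraction of its own charge and count its fall in decades, as on a logarithmic axis.

| flask | left-handed substrate | right-handed substrate | reagent | free catalyst | added ligand | remark | time |
|---|---|---|---|---|---|---|---|
| Saturday's | 0.20 M | 0.20 M | 0.60 M | 1 mM | 0.69 mM | the very flask that is asked about, followed so far |  |
| flask | 0.20 M | 0.20 M | 0.600 M | 1.0 mM | 0.69 mM |  | 5.0 d |

Saturday's run (percent of the left-handed substrate and right-handed substrate together charged)

| time / h | left-handed product / % | right-handed product / % |
|---|---|---|
| 3.00 | 5.2 | 0.1 |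
| 10.0 | 16.8 | 0.6 |
| 15.0 | 24.9 | 0.4 |
| 25.0 | 35.6 | 1.2 |
| 40.0 | 45.2 | 2.7 |
| 50.0 | 47.9 | 4.2 |

(standard deviation of a reading: 0.5 percentage points)

- free catalyst is single-handed; left-handed substrate and right-handed substrate are mirror images of each other, charged as a racemate, each of them at the stated concentration
- the earlier runs were read with a standard deviation of 0.5 percentage points
- steps under discussion: reagent + catalyst intermediate A -> free catalyst + left-handed product; reagent + catalyst intermediate B -> free catalyst + right-handed product; free catalyst + added ligand <-> idle complex; reagent + free catalyst -> spent catalyst A; free catalyst + right-handed substrate <-> catalyst intermediate B; 2 free catalyst -> spent catalyst B; free catalyst + left-handed substrate <-> catalyst intermediate A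
- an excess is below zero if the other one leads

- excess of left-handed product over right-handed product in the product at 2.5 h
- excess of left-handed product over right-handed product in the product at 5.0 d
- part of the left-handed substrate and right-handed substrate charged together that has reacted at 5.0 d

Saturday's run offers two ways to the ratio of the two speeds. The first uses the products: up to 10.0 h the left-handed readings sum to 22 percentage points and the right-handed to 0.7 points, a ratio of 31.4. The second uses the decades: the product readings at 50.0 h put left-handed substrate at a fraction 0.0420 of its charge, or 1.38 decades, and right-handed substrate at 0.916, or 0.0381 decades, a ratio of 36.1.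

The two ways part, and the product ratio is the one that cheats. By 10.0 h the readings of Saturday's run show a third of the left-handed substrate used, so that product no longer comes at the starting pace, and the right-handed sum stands against a scatter of 0.5 points per reading. Decades count that depletion in. So the decades lost by left-handed substrate per decade lost by right-handed substrate, the selectivity factor, is the reading carried forward.

Taking the two substrates as equal near the start, the products follow this ratio, and the excess, ratio minus one over ratio plus one, comes to 94.6% at 2.5 h. For later times, right-handed substrate falls by the left-handed decades divided by 36.1. The readings stop earlier than 5.0 d, so this reckoning commits to no left-handed rest there.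

The forecast gives an excess of 94.6% at 2.5 h, then an excess of 65% with 60% reacted at 5.0 d, expecting about 10.5 percent right-handed product and adding that “deactivation should accelerate and may cut this somewhat”.

The simulated flask gives an excess of 94.1% at 2.5 h, then an excess of 74.9% with 57.1% reacted at 5.0 d.

    reagent + catalyst intermediate A → free catalyst + left-handed product (k = 16.0 /M/h)
    reagent + catalyst intermediate B → free catalyst + right-handed product (k = 6.18 /M/h)
    free catalyst + added ligand ⇌ idle complex (K = 1520 /M, k = 2220 /M/h)
    reagent + free catalyst → spent catalyst A (k = 0.0794 /M/h)
    free catalyst + right-handed substrate ⇌ catalyst intermediate B (K = 4.80 /M, k = 324 /M/h)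
    2 free catalyst → spent catalyst B (k = 135 /M/h)
    free catalyst + left-handed substrate ⇌ catalyst intermediate A (K = 120 /M, k = 1200 /M/h)

At 5.00 d the flask keeps 0.21% of its left-handed substrate unbound, 2.68 decades down. The factor then puts right-handed substrate at 84.3% of its charge and the excess at 72.8%. The flask keeps 86% unbound and shows an excess of 74.9%, with 7.14% right-handed product against the forecast's 10.5 percent. The neighbour charged with 0.24 M of reagent keeps 17% of its left-handed substrate unbound at 5.00 d. The same reckoning gives right-handed substrate 95.2% and an excess of 89.1%. That neighbour keeps 97% unbound and ends at an excess of 92.5%.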